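**Retrosynthetic overview**
1. Target 17 ⇒ cis-3β,4β-diol 13 (angeloylation of the equatorial secondary O3, then acetylation of the axial tertiary O4). Diol 13 ⇒ bis-enone ketol 11 (hydrogenation of C1=C2, α-face hydride at C3).
2. 11 ⇒ trans-enedione 8: C15 is added to the C4 carbonyl. A Stork-Danheiser transposition then deletes the C1 oxygen and uncovers C3=O, and the same acid treatment turns the C8 silyl dienol ether into the C7(=C11)–C8=O enone.
3. 8 ⇒ (C5 epimerisation) cis adduct 7 ⇒ Diels-Alder disconnection of C5–C6 and C9–C10. Ring A is flat 2-methoxy-5-methyl-1,4-benzoquinone 6; C6–C9 and C11–C13 come as the cross-conjugated silyloxytriene 5 (three steps from methyl vinyl ketone).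
4. Enabling feature: in ring B the C8 carbonyl stands 1,3 to quaternary C10 (through C9) and 1,4 to C5, and C5 carries the oxygenated C4 of ring A. With C4 as a carbonyl, C10 is an enone β-carbon and C9 an enol ether terminus (matched polarity), and H5 is α to that carbonyl (cis to trans correction). The vicinal C3/C4 oxygens are those of a methoxyquinone, and the ring B enone is the keto tautomer of the dienol ether left by the triene.
5. Ring order: ring A is bought as the quinone, ring B is closed in the key step, and no other ring is formed.

Key step: step 4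

Remark: eudesmane numbering is used (ring A = C1, C2, C3, C4, C5, C10; ring B = C5 to C10; C14 on C10, C15 on C4, C11 to C13 the isopropylidene unit). β is the face of the C10 methyl.
Assumption: the complex made from (R,R)-TADDOL is taken to leave the α face of chelated 6 open. The sense of induction has to be checked on 8, and the equally available (S,S)-ligand is used if it proves opposite.

**Step 1**
Reactants: 1 methyl vinyl ketone
Product: 3 3-bromobut-3-en-2-one, via 3,4-dibromobutan-2-one 2 (not isolated)
Conditions: Br2, CH2Cl2, 0 °C; then Et3N, 0 °C → rt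
Reagents that add atoms: bromine, BrBr
Why: Bromination-dehydrobromination, in which bromine adds to the enone C=C and the base then removes the acidic α-hydrogen with loss of the β-bromide, is the standard route to α-bromoenones and leaves no stereocentre.

**Step 2**
Reactants: 3 3-bromobut-3-en-2-one
Product: 4 [(3-bromobuta-1,3-dien-2-yl)oxy](tert-butyl)dimethylsilane
Conditions: TBSOTf, Et3N, CH2Cl2, 0 °C
Reagents that add atoms: tert-butyldimethylsilyl trifluoromethanesulfonate, CC(C)(C)[Si](C)(C)OS(=O)(=O)C(F)(F)F
Why: Soft enolisation with a silyl triflate and a tertiary amine can only take the CH3 protons of the methyl ketone, which gives the 2-silyloxydiene without any stereocentre.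

**Step 3**
Reactants: 4 [(3-bromobuta-1,3-dien-2-yl)oxy](tert-butyl)dimethylsilane
Product: 5 tert-butyl(dimethyl)[(4-methyl-3-methylidenepenta-1,4-dien-2-yl)oxy]silane (silyloxy[3]dendralene)
Conditions: isopropenylmagnesium bromide, Pd(PPh3)4 (3 mol %), THF, 0 °C → rt
Reagents that add atoms: isopropenylmagnesium bromide, CC(=C)[Mg]Br
Why: In this Kumada coupling zerovalent palladium inserts only into the alkenyl C–Br bond (the enol silane C–O bond is inert), and transmetallation with the alkenyl Grignard reagent followed by reductive elimination gives the cross-conjugated triene, the usual entry to substituted [3]dendralenes.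

**Step 4**
Reactants: 5 silyloxy[3]dendralene; 6 2-methoxy-5-methyl-1,4-benzoquinone
Product: 7 (4aR,8aS)-6-(tert-butyldimethylsilyloxy)-2-methoxy-4a-methyl-7-(prop-1-en-2-yl)-4a,5,8,8a-tetrahydronaphthalene-1,4-dione (cis-fused; 10β-CH3 and 5β-H)
Conditions: (R,R)-TADDOL [(4R,5R)-2,2-dimethyl-α,α,α′,α′-tetraphenyl-1,3-dioxolane-4,5-dimethanol] (22 mol %), TiCl2(OiPr)2 (20 mol %), 4 Å MS, toluene, −78 → −30 °C
Reagents that add atoms: none
Why: The titanium complex binds 6 as a five-membered chelate through the C4 carbonyl oxygen and the C3 methoxy oxygen, and a normal-electron-demand, strongly asynchronous [4+2] cycloaddition follows in which C9, the enol silane terminus and most nucleophilic carbon of 5, bonds to C10, the β-carbon of the activated C4 enone, while C6 bonds to C5. The closest known type is the Diels-Alder reaction of 2-alkoxy-1,4-benzoquinones with simple dienes and 2-silyloxydienes promoted by chelating tetravalent titanium or tin Lewis acids, chiral titanium diolates included, and [3]dendralenes are known to add quinones through one diene arm. Ring B is the only ring closed, by intermolecular suprafacial addition of the C6=C7–C8=C9 diene across C5=C10 (in the stepwise limit a Mukaiyama-Michael addition at C10 followed by 6-endo-trig closure of the C5 titanium enolate on C6), which can only give the cis ring fusion. C10 and C5 are created together: their relative configuration follows from suprafacial addition to a ring double bond, their absolute configuration from the aryl groups of the TADDOL ligand, which cover one face of the chelated quinone so that the diene enters on the α face and the C10 methyl is left β, and endo/exo orientation creates no stereocentre because both diene termini are CH2. The step needs site selectivity in both partners and one regiochemistry: C2=C3 of 6 is switched off as a vinylogous ester by the methoxy group, the silyloxy arm of 5 outruns the isopropenyl arm because only attack through C9 develops an oxygen-stabilised cation (at C8), and chelation makes C4=O rather than C1=O the directing carbonyl. A second cycloaddition on the new C8=C7–C11=C12 diene of 7 should be slow because its s-cis form presses C12 against the OTBS group, so this unit stays as the masked C7(=C11)–C8=O enone.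

**Step 5**
Reactants: 7 cis adduct
Product: 8 (4aR,8aR)-6-(tert-butyldimethylsilyloxy)-2-methoxy-4a-methyl-7-(prop-1-en-2-yl)-4a,5,8,8a-tetrahydronaphthalene-1,4-dione (trans-fused; 10β-CH3 and 5α-H)
Conditions: DBU (10 mol %), CH2Cl2, rt
Reagents that add atoms: none
Why: Base-catalysed epimerisation through the extended C5 enolate (H5 is α to C4=O and vinylogously linked to C1=O) should drain the cis adduct into the more stable trans-fused enedione, with H5 axial on the α face anti to the C10 methyl, while quaternary C10 cannot change.

**Step 6**
Reactants: 8 trans-enedione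
Product: 9 (4R,4aR,8aR)-7-(tert-butyldimethylsilyloxy)-4-hydroxy-3-methoxy-4,8a-dimethyl-6-(prop-1-en-2-yl)-4a,5,8,8a-tetrahydronaphthalen-1(4H)-one (4β-OH and 4α-CH3)
Conditions: CeCl3 (anhydrous), MeLi, THF, −78 °C
Reagents that add atoms: methyllithium, [Li]C
Why: In this organocerium 1,2-addition the weakly basic, oxophilic reagent adds rather than enolises (as it does with other very acidic ketones such as 2-tetralone), picks C4=O because C1=O is a vinylogous ester next to a quaternary carbon, and comes from the α face because the axial C10 methyl covers the β face, which sets C4 with 4β-OH and 4α-CH3.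

**Step 7**
Reactants: 9 tertiary alcohol
Product: 11 4β-hydroxy-5αH-eudesma-1,7(11)-diene-3,8-dione (4R,5R,10S; bis-enone ketol), via allylic diol 10 (not isolated)
Conditions: LiAlH4, Et2O, 0 °C; then 2 M HCl, THF, 0 °C → rt
Reagents that add atoms: water, O
Why: In this Stork-Danheiser transposition hydride reduces the vinylogous ester carbonyl C1, aqueous acid ionises the methoxy-assisted C1 allylic alcohol and hydrolyses the enol ether to the C1=C2–C3=O enone, and the same acid protonates the silyl dienol ether at C12 (any C7-protonated isomer should conjugate under the conditions) to give the isopropylidene enone, so the transient C1 carbinol centre is destroyed and C4, C5 and C10 are untouched.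

**Step 8**
Reactants: 11 bis-enone ketol
Product: 12 4β-hydroxy-5αH-eudesm-7(11)-ene-3,8-dione (4R,5R,10R)
Conditions: H2 (1 atm), RhCl(PPh3)3 (5 mol %), benzene/EtOH, rt
Reagents that add atoms: none
Why: Homogeneous hydrogenation with RhCl(PPh3)3 reduces the disubstituted C1=C2 bond and leaves the tetrasubstituted C7=C11 bond alone, the selectivity known from steroidal 1,4-dien-3-ones, and creates no stereocentre.

**Step 9**
Reactants: 12 saturated ketol
Product: 13 3β,4β-dihydroxy-5αH-eudesm-7(11)-en-8-one (3S,4R,5R,10R)
Conditions: NaBH4 (0.5 equiv), MeOH/CH2Cl2 (1:1), −78 °C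
Reagents that add atoms: none
Why: Low-temperature borohydride reduction takes the saturated, α-oxygen-activated C3 ketone ahead of the hindered conjugated C8 enone, and axial attack on the α face, anti to the axial C4–O bond and away from the C10 methyl, gives the equatorial 3β-alcohol and thus the cis diol.

**Step 10**
Reactants: 14 angelic acid [(Z)-2-methylbut-2-enoic acid]
Product: 15 (Z)-2-methylbut-2-enoic 2,4,6-trichlorobenzoic anhydride
Conditions: 2,4,6-trichlorobenzoyl chloride, Et3N, toluene, rt; filtered and concentrated
Reagents that add atoms: 2,4,6-trichlorobenzoyl chloride, O=C(Cl)c1c(Cl)cc(Cl)cc1Cl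
Why: Yamaguchi-type mixed anhydride formation from the carboxylate and the hindered aroyl chloride runs at room temperature and does not touch the Z double bond.

**Step 11**
Reactants: 13 cis diol; 15 mixed anhydride
Product: 16 3β-angeloyloxy-4β-hydroxy-5αH-eudesm-7(11)-en-8-one
Conditions: Et3N, toluene, 80 °C
Reagents that add atoms: none
Why: Acyl transfer from the Yamaguchi-type anhydride takes place at the angeloyl carbonyl (the aroyl carbonyl is flanked by two ortho chlorines), the absence of a nucleophilic catalyst keeps the Z geometry, and only the equatorial secondary 3β-OH reacts because the axial tertiary 4β-OH is too hindered.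

**Step 12**
Reactants: 16 monoangelate
Product: 17 4β-acetoxy-3β-angeloyloxy-5αH-eudesm-7(11)-en-8-one (3S,4R,5R,10R; target)
Conditions: Ac2O, Sc(OTf)3 (5 mol %), MeCN, −20 °C
Reagents that add atoms: acetic anhydride, CC(=O)OC(C)=O
Why: Sc(OTf)3-catalysed acetylation with acetic anhydride is one of the few methods that esterify tertiary alcohols, the low temperature holds back elimination and Z to E isomerisation, and the C4–O bond is not broken, so the configuration is kept.

**Compound list**
1 | methyl vinyl ketone | C=CC(C)=O | starting material
2 | 3,4-dibromobutan-2-one (racemic) | CC(=O)C(Br)CBr | intermediate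
3 | 3-bromobut-3-en-2-one | C=C(Br)C(C)=O | intermediate
4 | [(3-bromobuta-1,3-dien-2-yl)oxy](tert-butyl)dimethylsilane | C=C(Br)C(=C)O[Si](C)(C)C(C)(C)C | intermediate
5 | tert-butyl(dimethyl)[(4-methyl-3-methylidenepenta-1,4-dien-2-yl)oxy]silane | C=C(C)C(=C)C(=C)O[Si](C)(C)C(C)(C)C | intermediate
6 | 2-methoxy-5-methyl-1,4-benzoquinone | COC1=CC(=O)C(C)=CC1=O | starting material
7 | cis Diels-Alder adduct (4aR,8aS) | COC1=CC(=O)[C@]2(C)CC(O[Si](C)(C)C(C)(C)C)=C(C(C)=C)C[C@@H]2C1=O | intermediate
8 | trans-enedione (4aR,8aR) | COC1=CC(=O)[C@]2(C)CC(O[Si](C)(C)C(C)(C)C)=C(C(C)=C)C[C@H]2C1=O | intermediate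
9 | C4 tertiary alcohol (4β-OH, 4α-CH3) | COC1=CC(=O)[C@]2(C)CC(O[Si](C)(C)C(C)(C)C)=C(C(C)=C)C[C@H]2[C@@]1(C)O | intermediate
10 | allylic diol (C1 carbinol configuration not relevant) | COC1=CC(O)[C@]2(C)CC(O[Si](C)(C)C(C)(C)C)=C(C(C)=C)C[C@H]2[C@@]1(C)O | intermediate
11 | 4β-hydroxy-5αH-eudesma-1,7(11)-diene-3,8-dione | O=C1C=C[C@]2(C)CC(=O)C(=C(C)C)C[C@H]2[C@@]1(C)O | intermediate
12 | 4β-hydroxy-5αH-eudesm-7(11)-ene-3,8-dione | O=C1CC[C@]2(C)CC(=O)C(=C(C)C)C[C@H]2[C@@]1(C)O | intermediate
13 | 3β,4β-dihydroxy-5αH-eudesm-7(11)-en-8-one | O[C@H]1CC[C@]2(C)CC(=O)C(=C(C)C)C[C@H]2[C@@]1(C)O | intermediate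
14 | angelic acid | C/C=C(/C)C(=O)O | starting material
15 | (Z)-2-methylbut-2-enoic 2,4,6-trichlorobenzoic anhydride | C/C=C(/C)C(=O)OC(=O)c1c(Cl)cc(Cl)cc1Cl | intermediate
16 | 3β-angeloyloxy-4β-hydroxy-5αH-eudesm-7(11)-en-8-one | C/C=C(/C)C(=O)O[C@H]1CC[C@]2(C)CC(=O)C(=C(C)C)C[C@H]2[C@@]1(C)O | intermediate
17 | 4β-acetoxy-3β-angeloyloxy-5αH-eudesm-7(11)-en-8-one | C/C=C(/C)C(=O)O[C@H]1CC[C@]2(C)CC(=O)C(=C(C)C)C[C@H]2[C@@]1(C)OC(C)=O | target

Total step count: 12. Longest linear sequence: 11 (steps 1 to 9, 11 and 12).

**Steps most likely to fail**

**Step 4.**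
- What may go wrong: too little facial discrimination on the chelated quinone; loss of turnover because the adduct keeps the chelating α-methoxy enone unit; part of the cycloaddition running through the isopropenyl arm; loss of the silyl group.
- Fallback (a covalently bound auxiliary with separation of diastereomers in place of catalyst control): it sets out from 6. Acid-catalysed alkoxy exchange with (−)-menthol (CSA, toluene, removal of methanol) would give 2-[(1R,2S,5R)-menthyloxy]-5-methyl-1,4-benzoquinone F1.
- Thermal Diels-Alder reaction of F1 with 5 (toluene, 80 °C) is again directed by the C4 carbonyl. It would give two diastereomeric cis adducts, the one with 10β-CH3 and 5β-H being the menthyl cis adduct F2.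
- DBU would give the menthyl trans-enedione F3, and the diastereomers are separated at this stage by crystallisation or chromatography.
- MeLi/CeCl3 would give the menthyl tertiary alcohol F4 and LiAlH4 the menthyl allylic diol F5. Aqueous HCl then expels menthol where the main route expels methanol, and the sequence comes back to the route at 11.

**Step 6.**
- What may go wrong: deprotonation at C5 in place of addition; attack at the C1 carbonyl or conjugate attack at C2; approach from the β face.
- Fallback (C15 brought in as a methylene group and reduced afterwards): it sets out from 8. Corey-Chaykovsky epoxidation with dimethylsulfonium methylide (Me3SI, n-BuLi, THF, −10 °C) is a 1,2-selective and irreversible addition. It should again come from the α face and would give the 4β,15-spiro-epoxide F6.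
- The LiAlH4 treatment of step 7 then opens the epoxide at its CH2 terminus while it reduces C1=O. The sequence comes back to the route at 10 without passing through 9.

**Step 12.**
- What may go wrong: elimination of the axial tertiary alcohol; Z to E isomerisation of the angelate; no conversion because of the 1,3-diaxial C10 methyl.
- Fallback (the tertiary acetate is made first, by ring opening rather than by acylation): it sets out from 13. Trimethyl orthoacetate with catalytic CSA (CH2Cl2, rt) would give the cyclic 3,4-orthoacetate F7.
- Mild hydrolysis (80 % aqueous AcOH, rt) follows the known preference of such orthoesters to free the equatorial hydroxyl and keep the ester on the axial oxygen. It would give 4β-acetoxy-3β-hydroxy-5αH-eudesm-7(11)-en-8-one F8.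
- Acylation of the free 3β-OH with 15 in toluene at 80 °C, kept near neutral to hold back acetyl migration, comes back to the route at 17.

**Further compounds**
F1 | step 4 | 2-[(1R,2S,5R)-menthyloxy]-5-methyl-1,4-benzoquinone | C[C@@H]1CC[C@H]([C@@H](C1)OC2=CC(=O)C(C)=CC2=O)C(C)C
F2 | step 4 | menthyl cis adduct | C[C@@H]1CC[C@H]([C@@H](C1)OC2=CC(=O)[C@]3(C)CC(O[Si](C)(C)C(C)(C)C)=C(C(C)=C)C[C@@H]3C2=O)C(C)C
F3 | step 4 | menthyl trans-enedione | C[C@@H]1CC[C@H]([C@@H](C1)OC2=CC(=O)[C@]3(C)CC(O[Si](C)(C)C(C)(C)C)=C(C(C)=C)C[C@H]3C2=O)C(C)C
F4 | step 4 | menthyl tertiary alcohol | C[C@@H]1CC[C@H]([C@@H](C1)OC2=CC(=O)[C@]3(C)CC(O[Si](C)(C)C(C)(C)C)=C(C(C)=C)C[C@H]3[C@@]2(C)O)C(C)C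
F5 | step 4 | menthyl allylic diol | C[C@@H]1CC[C@H]([C@@H](C1)OC2=CC(O)[C@]3(C)CC(O[Si](C)(C)C(C)(C)C)=C(C(C)=C)C[C@H]3[C@@]2(C)O)C(C)C
F6 | step 6 | 4β,15-spiro-epoxide | COC1=CC(=O)[C@]2(C)CC(O[Si](C)(C)C(C)(C)C)=C(C(C)=C)C[C@H]2[C@@]1(C3)O3
F7 | step 12 | cyclic 3,4-orthoacetate | COC1(C)O[C@H]2CC[C@]3(C)CC(=O)C(=C(C)C)C[C@H]3[C@@]2(C)O1
F8 | step 12 | 4β-acetoxy-3β-hydroxy-5αH-eudesm-7(11)-en-8-one | O[C@H]1CC[C@]2(C)CC(=O)C(=C(C)C)C[C@H]2[C@@]1(C)OC(C)=O
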